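**Retrosynthetic overview**

1. The strategy rests on C3 of the 6,7-dihydroxycoumarin: it carries the caffeoyl 4-oxygen and lies alpha to the C2 lactone carbonyl, so C3 is the CH2 of an aryloxyacetic acid, O1–C2 is that acid's aryl ester with a salicylaldehyde, and C4 is the formyl carbon.
2. Key disconnection: C3=C4 of the pyranone ring, opened to the 2-formylaryl aryloxyacetate 18 that already carries the whole protected caffeoyl–danshensu ester. The pyranone is the only skeletal ring the route builds (the three benzene rings are bought) and it is closed last, so the lactone never meets the earlier basic steps.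
3. Ester 18 comes from aryloxyacetic acid 14 and salicylaldehyde 17. For 17 the acetonide is put on benzene-1,2,4-triol first and the formyl group is added afterwards, because ketalising a catechol that already bears a para formyl group is unreliable.
4. Acid 14 comes from the cinnamate Cα=Cβ disconnection: Knoevenagel–Doebner condensation of aldehyde 4 (3,4-dihydroxybenzaldehyde, 4-O-alkylated with allyl bromoacetate, 3-O-MOM) with malonic half-ester 11 (Meldrum's acid opened by protected (R)-danshensu 9), then deallylation.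
5. The only stereocentre is bought with (R)-danshensu and is never touched at carbon. Two acetonides, one MOM ether and one tert-butyl ester fall together in a final acid step.

Key step: step 13

Remark: (R)-danshensu is taken as the free acid of the natural (R) enantiomer; if it is supplied as the sodium salt it is acidified before step 3.

**Route**

Step 1
Reactants: 1 3,4-dihydroxybenzaldehyde; 2 allyl bromoacetate
Product: 3 allyl 2-(4-formyl-2-hydroxyphenoxy)acetate
Conditions: NaHCO3, NaI (cat.), DMF, 40 °C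
Reagents that add atoms: none
Why: Williamson O-alkylation in which the weak base ionises only the more acidic 4-hydroxyl (para to the formyl group), so the reactive alpha-bromo ester should be taken up at O4 and the 3-hydroxyl left free.

Step 2
Reactants: 3 allyl 2-(4-formyl-2-hydroxyphenoxy)acetate
Product: 4 allyl 2-[4-formyl-2-(methoxymethoxy)phenoxy]acetate
Conditions: MOMCl, i-Pr2NEt, CH2Cl2, 0 °C to rt
Reagents that add atoms: chloromethyl methyl ether COCCl
Why: O-alkylation of the remaining phenol by the alpha-chloro ether under amine base, which leaves aldehyde and allyl ester alone and also blocks later lactonisation of this hydroxyl onto the neighbouring acetic acid unit.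

Step 3
Reactants: 5 (R)-danshensu
Product: 6 methyl (2R)-3-(3,4-dihydroxyphenyl)-2-hydroxypropanoate
Conditions: MeOH, H2SO4 (cat.), 50 °C, under N2
Reagents that add atoms: methanol CO
Why: Fischer esterification; the acidic medium cannot epimerise the alpha-hydroxy centre and the catechol is inert.

Step 4
Reactants: 6 methyl (2R)-3-(3,4-dihydroxyphenyl)-2-hydroxypropanoate
Product: 7 methyl (2R)-3-(2,2-dimethyl-1,3-benzodioxol-5-yl)-2-hydroxypropanoate
Conditions: Me2C(OMe)2, TsOH·H2O (cat.), benzene, reflux through 4 Å MS (Soxhlet); aqueous NaHCO3 then dilute citric acid wash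
Reagents that add atoms: 2,2-dimethoxypropane COC(C)(C)OC
Why: acid-catalysed transketalisation of an electron-rich catechol driven by removal of methanol; only the vicinal phenol pair can form the five-membered ketal, and any mixed ketal at the secondary hydroxyl should be lost in the work-up.

Step 5
Reactants: 7 methyl (2R)-3-(2,2-dimethyl-1,3-benzodioxol-5-yl)-2-hydroxypropanoate
Product: 8 (2R)-3-(2,2-dimethyl-1,3-benzodioxol-5-yl)-2-hydroxypropanoic acid
Conditions: LiOH·H2O, THF/H2O, 0 °C; then 1 M HCl to pH 3 at 0 °C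
Reagents that add atoms: lithium hydroxide [Li+].[OH-]
Why: ester saponification; the alkoxide/carboxylate formed is not prone to alpha-deprotonation, and brief cold acidification spares the aryl acetonide.

Step 6
Reactants: 8 (2R)-3-(2,2-dimethyl-1,3-benzodioxol-5-yl)-2-hydroxypropanoic acid
Product: 9 tert-butyl (2R)-3-(2,2-dimethyl-1,3-benzodioxol-5-yl)-2-hydroxypropanoate
Conditions: O-tert-butyl-N,N'-diisopropylisourea, CH2Cl2, rt
Reagents that add atoms: O-tert-butyl-N,N'-diisopropylisourea CC(C)N=C(OC(C)(C)C)NC(C)C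
Why: isourea esterification in which only the carboxylic acid is acidic enough to protonate the reagent and capture the tert-butyl group, so the secondary alcohol should stay free without any added acid that would endanger the acetonide.

Step 7
Reactants: 9 tert-butyl (2R)-3-(2,2-dimethyl-1,3-benzodioxol-5-yl)-2-hydroxypropanoate; 10 Meldrum's acid
Product: 11 3-{[(2R)-1-tert-butoxy-3-(2,2-dimethyl-1,3-benzodioxol-5-yl)-1-oxopropan-2-yl]oxy}-3-oxopropanoic acid
Conditions: toluene, 100 °C
Reagents that add atoms: none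
Why: thermal ring-opening acylation of the secondary alcohol by Meldrum's acid with loss of acetone, the standard neutral entry to malonic half-esters, which does not involve the stereocentre's C–H.

Step 8
Reactants: 4 allyl 2-[4-formyl-2-(methoxymethoxy)phenoxy]acetate; 11 3-{[(2R)-1-tert-butoxy-3-(2,2-dimethyl-1,3-benzodioxol-5-yl)-1-oxopropan-2-yl]oxy}-3-oxopropanoic acid
Product: 13 allyl 2-{4-[(E)-3-{[(2R)-1-tert-butoxy-3-(2,2-dimethyl-1,3-benzodioxol-5-yl)-1-oxopropan-2-yl]oxy}-3-oxoprop-1-en-1-yl]-2-(methoxymethoxy)phenoxy}acetate, via arylidenemalonic half-ester 12 (not isolated)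
Conditions: pyridine, piperidine (cat.), 50 °C
Reagents that add atoms: none
Why: Knoevenagel–Doebner condensation, in which amine-catalysed addition of the half-ester methylene to the aldehyde is followed by pyridine-promoted decarboxylation to the thermodynamically favoured E-cinnamate; the bases are too weak to deprotonate alpha to the tert-butyl ester.

Step 9
Reactants: 13 allyl 2-{4-[(E)-3-{[(2R)-1-tert-butoxy-3-(2,2-dimethyl-1,3-benzodioxol-5-yl)-1-oxopropan-2-yl]oxy}-3-oxoprop-1-en-1-yl]-2-(methoxymethoxy)phenoxy}acetate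
Product: 14 2-{4-[(E)-3-{[(2R)-1-tert-butoxy-3-(2,2-dimethyl-1,3-benzodioxol-5-yl)-1-oxopropan-2-yl]oxy}-3-oxoprop-1-en-1-yl]-2-(methoxymethoxy)phenoxy}acetic acid
Conditions: Pd(PPh3)4 (cat.), morpholine, THF, rt; cold dilute citric acid work-up
Reagents that add atoms: none
Why: Tsuji–Trost deallylation, in which zerovalent palladium ionises only the allyl ester and morpholine traps the allyl fragment; the cinnamate, tert-butyl ester, MOM ether and acetonide are not allylic and should stay untouched under these neutral conditions.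

Step 10
Reactants: 15 benzene-1,2,4-triol
Product: 16 2,2-dimethyl-1,3-benzodioxol-5-ol
Conditions: Me2C(OMe)2, TsOH·H2O (cat.), benzene, reflux through 4 Å MS (Soxhlet), under Ar
Reagents that add atoms: 2,2-dimethoxypropane COC(C)(C)OC
Why: acid-catalysed ketalisation of the only vicinal hydroxyl pair of an electron-rich triol (as for pyrogallol), which leaves the isolated 4-hydroxyl free.

Step 11
Reactants: 16 2,2-dimethyl-1,3-benzodioxol-5-ol
Product: 17 6-hydroxy-2,2-dimethyl-1,3-benzodioxole-5-carbaldehyde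
Conditions: MgCl2, Et3N, (CH2O)n, MeCN, reflux; cold 1 M HCl work-up
Reagents that add atoms: paraformaldehyde, as formaldehyde C=O
Why: Casnati–Skattebøl magnesium-mediated ortho-formylation, in which the magnesium phenoxide delivers formaldehyde to an ortho carbon and a second formaldehyde accepts hydride; the less hindered ortho position (C6, not the one next to the dioxole oxygen) should react, as with sesamol.

Step 12
Reactants: 14 2-{4-[(E)-3-{[(2R)-1-tert-butoxy-3-(2,2-dimethyl-1,3-benzodioxol-5-yl)-1-oxopropan-2-yl]oxy}-3-oxoprop-1-en-1-yl]-2-(methoxymethoxy)phenoxy}acetic acid; 17 6-hydroxy-2,2-dimethyl-1,3-benzodioxole-5-carbaldehyde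
Product: 18 6-formyl-2,2-dimethyl-1,3-benzodioxol-5-yl 2-{4-[(E)-3-{[(2R)-1-tert-butoxy-3-(2,2-dimethyl-1,3-benzodioxol-5-yl)-1-oxopropan-2-yl]oxy}-3-oxoprop-1-en-1-yl]-2-(methoxymethoxy)phenoxy}acetate
Conditions: EDC·HCl, DMAP (cat.), CH2Cl2, 0 °C; cold dilute citric acid wash, short silica plug, used at once
Reagents that add atoms: none
Why: Steglich esterification in which the salicylaldehyde hydroxyl is the only nucleophile; the activated aryl ester is kept cold and not stored, and any material that already closes to the coumarin under DMAP is simply the product of step 13.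

Step 13
Reactants: 18 6-formyl-2,2-dimethyl-1,3-benzodioxol-5-yl 2-{4-[(E)-3-{[(2R)-1-tert-butoxy-3-(2,2-dimethyl-1,3-benzodioxol-5-yl)-1-oxopropan-2-yl]oxy}-3-oxoprop-1-en-1-yl]-2-(methoxymethoxy)phenoxy}acetate
Product: 20 tert-butyl (2R)-3-(2,2-dimethyl-1,3-benzodioxol-5-yl)-2-{[(E)-3-{4-[(2,2-dimethyl-6-oxo-6H-[1,3]dioxolo[4,5-g]chromen-7-yl)oxy]-3-(methoxymethoxy)phenyl}prop-2-enoyl]oxy}propanoate, via aldol adduct 19 (not isolated)
Conditions: DBU (0.3 equiv), 4 Å MS, MeCN, 0 °C to rt
Reagents that add atoms: none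
Why: DBU reversibly deprotonates the O–CH2–C(=O)OAr methylene, the most acidic C–H in 18 because it is flanked by the aryl ether oxygen and by the carbonyl of an ester of an electron-poor 2-formylphenol; the enolate carbon adds to the ortho formyl carbon to give aldol 19, and E1cB loss of water forms C3=C4 and the conjugated 2-pyranone. This is the intramolecular Knoevenagel (Perkin-type) closure known for O-(aryloxyacetyl)salicylaldehydes on the way to 3-aryloxycoumarins. The lactone ring closes at C3–C4 in a favoured 6-(enolendo)-exo-trig mode, and the dehydration makes the closure irreversible. No stereocentre is created: the two transient centres of 19 are erased on dehydration and the (R) centre is a spectator. The step needs C–H selectivity for the aryloxyacetate methylene over the alpha C–H of the acyloxy tert-butyl ester, and the closure must outrun acyl transfer from the activated aryl ester. The lower pKa and open position of the methylene, the ortho placement of the aldehyde, a substoichiometric amidine base (a trialkylamine would be expected to need heating), low temperature and sieves to hold back water should secure both.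

Step 14
Reactants: 20 tert-butyl (2R)-3-(2,2-dimethyl-1,3-benzodioxol-5-yl)-2-{[(E)-3-{4-[(2,2-dimethyl-6-oxo-6H-[1,3]dioxolo[4,5-g]chromen-7-yl)oxy]-3-(methoxymethoxy)phenyl}prop-2-enoyl]oxy}propanoate
Product: 21 (2R)-3-(3,4-dihydroxyphenyl)-2-{[(E)-3-{4-[(6,7-dihydroxy-2-oxo-2H-chromen-3-yl)oxy]-3-hydroxyphenyl}prop-2-enoyl]oxy}propanoic acid (CNP0318082.1)
Conditions: TFA/H2O (9:1), degassed, dilute, 0 °C to rt, under Ar; evaporation, reversed-phase purification
Reagents that add atoms: none
Why: one acid treatment should hydrolyse both aryl ketals and the MOM acetal and cleave the tert-butyl ester by alkyl–oxygen fission, while the cinnamate ester, the lactone, the diaryl ether and the stereocentre (no enolisation in acid) are stable in cold aqueous TFA.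

**Compound list**

1 | 3,4-dihydroxybenzaldehyde | O=Cc1ccc(O)c(O)c1 | starting material
2 | allyl bromoacetate | C=CCOC(=O)CBr | starting material
3 | allyl 2-(4-formyl-2-hydroxyphenoxy)acetate | C=CCOC(=O)COc1ccc(C=O)cc1O | intermediate
4 | allyl 2-[4-formyl-2-(methoxymethoxy)phenoxy]acetate | C=CCOC(=O)COc1ccc(C=O)cc1OCOC | intermediate
5 | (R)-danshensu, (2R)-3-(3,4-dihydroxyphenyl)-2-hydroxypropanoic acid | O[C@H](Cc1ccc(O)c(O)c1)C(=O)O | starting material
6 | methyl (2R)-3-(3,4-dihydroxyphenyl)-2-hydroxypropanoate | O[C@H](Cc1ccc(O)c(O)c1)C(=O)OC | intermediate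
7 | methyl (2R)-3-(2,2-dimethyl-1,3-benzodioxol-5-yl)-2-hydroxypropanoate | O[C@H](Cc1ccc2OC(C)(C)Oc2c1)C(=O)OC | intermediate
8 | (2R)-3-(2,2-dimethyl-1,3-benzodioxol-5-yl)-2-hydroxypropanoic acid | O[C@H](Cc1ccc2OC(C)(C)Oc2c1)C(=O)O | intermediate
9 | tert-butyl (2R)-3-(2,2-dimethyl-1,3-benzodioxol-5-yl)-2-hydroxypropanoate | O[C@H](Cc1ccc2OC(C)(C)Oc2c1)C(=O)OC(C)(C)C | intermediate
10 | Meldrum's acid (2,2-dimethyl-1,3-dioxane-4,6-dione) | CC1(C)OC(=O)CC(=O)O1 | starting material
11 | malonic half-ester of 9, 3-{[(2R)-1-tert-butoxy-3-(2,2-dimethyl-1,3-benzodioxol-5-yl)-1-oxopropan-2-yl]oxy}-3-oxopropanoic acid | OC(=O)CC(=O)O[C@H](Cc1ccc2OC(C)(C)Oc2c1)C(=O)OC(C)(C)C | intermediate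
12 | arylidenemalonic half-ester from 4 and 11 (alkene geometry not defined, not isolated) | C=CCOC(=O)COc1ccc(C=C(C(=O)O)C(=O)O[C@H](Cc2ccc3OC(C)(C)Oc3c2)C(=O)OC(C)(C)C)cc1OCOC | intermediate
13 | allyl 2-{4-[(E)-3-{[(2R)-1-tert-butoxy-3-(2,2-dimethyl-1,3-benzodioxol-5-yl)-1-oxopropan-2-yl]oxy}-3-oxoprop-1-en-1-yl]-2-(methoxymethoxy)phenoxy}acetate | C=CCOC(=O)COc1ccc(/C=C/C(=O)O[C@H](Cc2ccc3OC(C)(C)Oc3c2)C(=O)OC(C)(C)C)cc1OCOC | intermediate
14 | 2-{4-[(E)-3-{[(2R)-1-tert-butoxy-3-(2,2-dimethyl-1,3-benzodioxol-5-yl)-1-oxopropan-2-yl]oxy}-3-oxoprop-1-en-1-yl]-2-(methoxymethoxy)phenoxy}acetic acid | OC(=O)COc1ccc(/C=C/C(=O)O[C@H](Cc2ccc3OC(C)(C)Oc3c2)C(=O)OC(C)(C)C)cc1OCOC | intermediate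
15 | benzene-1,2,4-triol | Oc1ccc(O)c(O)c1 | starting material
16 | 2,2-dimethyl-1,3-benzodioxol-5-ol | CC1(C)Oc2ccc(O)cc2O1 | intermediate
17 | 6-hydroxy-2,2-dimethyl-1,3-benzodioxole-5-carbaldehyde | O=Cc1cc2OC(C)(C)Oc2cc1O | intermediate
18 | 6-formyl-2,2-dimethyl-1,3-benzodioxol-5-yl ester of acid 14 (2-formylaryl aryloxyacetate, key-step precursor) | O=Cc1cc2OC(C)(C)Oc2cc1OC(=O)COc1ccc(/C=C/C(=O)O[C@H](Cc2ccc3OC(C)(C)Oc3c2)C(=O)OC(C)(C)C)cc1OCOC | intermediate
19 | aldol adduct, tert-butyl (2R)-3-(2,2-dimethyl-1,3-benzodioxol-5-yl)-2-{[(E)-3-{4-[(8-hydroxy-2,2-dimethyl-6-oxo-7,8-dihydro-6H-[1,3]dioxolo[4,5-g]chromen-7-yl)oxy]-3-(methoxymethoxy)phenyl}prop-2-enoyl]oxy}propanoate (mixture at the two new ring carbons, not isolated) | O=C(/C=C/c1ccc(OC2C(O)c3cc4OC(C)(C)Oc4cc3OC2=O)c(OCOC)c1)O[C@H](Cc1ccc2OC(C)(C)Oc2c1)C(=O)OC(C)(C)C | intermediate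
20 | fully protected target, tert-butyl (2R)-3-(2,2-dimethyl-1,3-benzodioxol-5-yl)-2-{[(E)-3-{4-[(2,2-dimethyl-6-oxo-6H-[1,3]dioxolo[4,5-g]chromen-7-yl)oxy]-3-(methoxymethoxy)phenyl}prop-2-enoyl]oxy}propanoate | O=C(/C=C/c1ccc(Oc2cc3cc4OC(C)(C)Oc4cc3oc2=O)c(OCOC)c1)O[C@H](Cc1ccc2OC(C)(C)Oc2c1)C(=O)OC(C)(C)C | intermediate
21 | CNP0318082.1, (2R)-3-(3,4-dihydroxyphenyl)-2-{[(E)-3-{4-[(6,7-dihydroxy-2-oxo-2H-chromen-3-yl)oxy]-3-hydroxyphenyl}prop-2-enoyl]oxy}propanoic acid | O=C(/C=C/c1ccc(Oc2cc3cc(O)c(O)cc3oc2=O)c(O)c1)O[C@H](Cc1ccc(O)c(O)c1)C(=O)O | target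

**Step count and risks**

Total steps: 14. Longest linear sequence: 10 steps (5 → 6 → 7 → 8 → 9 → 11 → 13 → 14 → 18 → 20 → 21; steps 3–9 and 12–14).

Steps most likely to fail:

Step 13 (key step). The base may trigger acyl transfer from the activated 2-formylaryl ester (to traces of water, to the amidine, or by ketene loss) faster than the aldol closure, and prolonged exposure to base may erode the configuration alpha to the tert-butyl ester. The fallback closes the pyranone ring on a small achiral fragment by the thermal one-pot Perkin-type condensation and attaches the chiral half afterwards. It sets out from 4. Deallylation with Pd(PPh3)4 and morpholine in THF should give 2-[4-formyl-2-(methoxymethoxy)phenoxy]acetic acid F1. Heating F1 with 17 and DCC in DMSO at about 100 °C should pass through 6-formyl-2,2-dimethyl-1,3-benzodioxol-5-yl 2-[4-formyl-2-(methoxymethoxy)phenoxy]acetate F2, formed in the flask, and give 4-[(2,2-dimethyl-6-oxo-6H-[1,3]dioxolo[4,5-g]chromen-7-yl)oxy]-3-(methoxymethoxy)benzaldehyde F3. Knoevenagel–Doebner condensation of F3 with half-ester 11 (pyridine, cat. piperidine, 50 °C) then comes back to the route at 20.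

Step 8. The hindered half-ester may condense slowly, so that plain decarboxylation of 11 and slow aminolysis of the allyl aryloxyacetate by piperidine compete. The fallback replaces the condensation by a Horner–Wadsworth–Emmons olefination. It sets out from 9. Acylation with diethylphosphonoacetic acid (EDC·HCl, cat. DMAP, CH2Cl2) should give tert-butyl (2R)-2-{[2-(diethoxyphosphoryl)acetyl]oxy}-3-(2,2-dimethyl-1,3-benzodioxol-5-yl)propanoate F4. Masamune–Roush olefination of F4 with aldehyde 4 (LiCl, i-Pr2NEt, MeCN, rt) should give the E-cinnamate and comes back to the route at 13.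

Step 14. The freed electron-rich catechol rings may capture tert-butyl cation or the formaldehyde equivalent from the MOM group, and slow hydrolysis of the acetonide on the electron-poor coumarin ring may force long acid exposure. The fallback stages the deprotection so that the formaldehyde unit is removed and trapped before any catechol is free. It sets out from 20. ZnBr2 and n-PrSH in CH2Cl2 at 0 °C should remove only the MOM ether, with its methylene carried off on sulfur, and give tert-butyl (2R)-3-(2,2-dimethyl-1,3-benzodioxol-5-yl)-2-{[(E)-3-{4-[(2,2-dimethyl-6-oxo-6H-[1,3]dioxolo[4,5-g]chromen-7-yl)oxy]-3-hydroxyphenyl}prop-2-enoyl]oxy}propanoate F5. Aqueous TFA on F5 then releases only acetone and the tert-butyl group and comes back to the route at 21.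

**Further compounds**

F1 | step 13 | 2-[4-formyl-2-(methoxymethoxy)phenoxy]acetic acid | O=Cc1ccc(OCC(=O)O)c(OCOC)c1
F2 | step 13 | 6-formyl-2,2-dimethyl-1,3-benzodioxol-5-yl 2-[4-formyl-2-(methoxymethoxy)phenoxy]acetate | O=Cc1cc2OC(C)(C)Oc2cc1OC(=O)COc1ccc(C=O)cc1OCOC
F3 | step 13 | 4-[(2,2-dimethyl-6-oxo-6H-[1,3]dioxolo[4,5-g]chromen-7-yl)oxy]-3-(methoxymethoxy)benzaldehyde | O=Cc1ccc(Oc2cc3cc4OC(C)(C)Oc4cc3oc2=O)c(OCOC)c1
F4 | step 8 | tert-butyl (2R)-2-{[2-(diethoxyphosphoryl)acetyl]oxy}-3-(2,2-dimethyl-1,3-benzodioxol-5-yl)propanoate | CCOP(=O)(OCC)CC(=O)O[C@H](Cc1ccc2OC(C)(C)Oc2c1)C(=O)OC(C)(C)C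
F5 | step 14 | tert-butyl (2R)-3-(2,2-dimethyl-1,3-benzodioxol-5-yl)-2-{[(E)-3-{4-[(2,2-dimethyl-6-oxo-6H-[1,3]dioxolo[4,5-g]chromen-7-yl)oxy]-3-hydroxyphenyl}prop-2-enoyl]oxy}propanoate | O=C(/C=C/c1ccc(Oc2cc3cc4OC(C)(C)Oc4cc3oc2=O)c(O)c1)O[C@H](Cc1ccc2OC(C)(C)Oc2c1)C(=O)OC(C)(C)C
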